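**Retrosynthetic overview** (germacrane numbering: C6 = lactone O–CH, C7 = ring-fusion CH, C9 = CH–OAc, C1=C10 and C4=C5 = ring alkenes, C15 = CH2O-isovalerate)
1. Ten-membered ring: closed last by ring-closing metathesis at C1=C10 (ring-cis) on a diene that already carries the lactone and both esters.
2. cis-α-Methylene-γ-lactone (first ring): carbonylative lactonisation of a C6-hydroxy C11 vinyl triflate, derived from the acyl carbon of an aldol adduct (imide → Weinreb amide → methyl ketone → enol triflate).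
3. Key bond C6–C7: intermolecular Evans syn-aldol joining fragment B (N-acyl oxazolidinone; C7–C11, C14; C9 preset) with fragment A ((Z)-enal; C1–C6, C15); it sets C6 and C7.
4. Fragment A from syn-carbocupration of a 4-alkoxybut-2-ynoate (fixes C4=C5); fragment B from CBS reduction of an isopropenyl ketone (sets C9).

Assumption: the SMILES is read as (6R,7R,9S) with a cis-fused lactone, C1=C10 cis in the ring and C4=C5 trans in the ring (both are Z by CIP).

Abbreviations: PMB = 4-methoxybenzyl; PMBO-methyl = [(4-methoxybenzyl)oxy]methyl; TBS = tert-butyldimethylsilyl; TES = triethylsilyl; Tf = trifluoromethanesulfonyl.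

**Fragment A**

Step 1
Reactants: 1 prop-2-yn-1-ol
Product: 2 1-methoxy-4-[(prop-2-yn-1-yloxy)methyl]benzene
Conditions: NaH, PMBCl, Bu4NI (cat.), THF, 0 °C → rt
Reagents that add atoms: 4-methoxybenzyl chloride, COc1ccc(CCl)cc1
Why: Williamson ether synthesis of the primary alkoxide with a reactive benzylic chloride; the alkyne C–H is not touched by the alkoxide.

Step 2
Reactants: 2 1-methoxy-4-[(prop-2-yn-1-yloxy)methyl]benzene
Product: 4 methyl 4-[(4-methoxybenzyl)oxy]but-2-ynoate, via lithium acetylide 3 (not isolated)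
Conditions: nBuLi, THF, −78 °C; ClCO2Me, −78 → 0 °C
Reagents that add atoms: methyl chloroformate, COC(=O)Cl
Why: Deprotonation of the terminal alkyne and C-acylation of the acetylide by the chloroformate is a standard ynoate synthesis.

Step 3
Reactants: 4 methyl 4-[(4-methoxybenzyl)oxy]but-2-ynoate; 5 but-3-en-1-ylmagnesium bromide
Product: 7 methyl (2Z)-3-(PMBO-methyl)hepta-2,6-dienoate, via alkenylcopper 6 (not isolated)
Conditions: 5, CuBr·SMe2 (1.3 equiv each), THF, −40 °C; then 4, −78 °C; MeOH at −78 °C, then aq. NH4Cl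
Reagents that add atoms: none
Why: Conjugate syn-carbocupration of the ynoate followed by protonation of the configurationally stable alkenylcopper at −78 °C places the new chain cis to H, so the ester and CH2OPMB end up cis (the C4=C5 geometry of the target).

Step 4
Reactants: 7 methyl (2Z)-3-(PMBO-methyl)hepta-2,6-dienoate
Product: 8 (2Z)-3-(PMBO-methyl)hepta-2,6-dien-1-ol
Conditions: iBu2AlH (2.3 equiv), CH2Cl2, −78 °C; aq. potassium sodium tartrate
Reagents that add atoms: none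
Why: 1,2-Reduction of the enoate by DIBAL-H gives the allylic alcohol without touching alkene geometry.

Step 5
Reactants: 8 (2Z)-3-(PMBO-methyl)hepta-2,6-dien-1-ol
Product: 9 (2Z)-3-(PMBO-methyl)hepta-2,6-dienal
Conditions: MnO2 (15 equiv), CH2Cl2, rt; used at once
Reagents that add atoms: none
Why: Neutral allylic oxidation with MnO2 gives the enal with retention of the (Z) geometry, as in nerol → neral.

**Fragment B**

Step 6
Reactants: 10 methyl 4-chloro-4-oxobutanoate
Product: 11 methyl 4-[methoxy(methyl)amino]-4-oxobutanoate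
Conditions: MeONHMe·HCl, Et3N (2.2 equiv), CH2Cl2, 0 °C
Reagents that add atoms: N,O-dimethylhydroxylamine hydrochloride, CNOC.Cl
Why: Amidation of the acid chloride gives the Weinreb amide while the methyl ester stays intact.

Step 7
Reactants: 11 methyl 4-[methoxy(methyl)amino]-4-oxobutanoate; 12 prop-1-en-2-ylmagnesium bromide
Product: 13 methyl 5-methyl-4-oxohex-5-enoate
Conditions: 12 (1.2 equiv), THF, −20 °C; cold 1 M HCl quench
Reagents that add atoms: none
Why: Weinreb ketone synthesis: the chelated tetrahedral adduct stops at the ketone stage and the amide reacts faster than the methyl ester at −20 °C.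

Step 8
Reactants: 13 methyl 5-methyl-4-oxohex-5-enoate
Product: 14 methyl (4S)-4-hydroxy-5-methylhex-5-enoate
Conditions: (R)-2-methyl-CBS-oxazaborolidine (20 mol%), catecholborane (1.5 equiv), toluene, −78 °C; MeOH quench
Reagents that add atoms: none
Why: Corey–Bakshi–Shibata reduction with the isopropenyl group as the large substituent delivers hydride to give the (S)-allylic alcohol (C9); any minor enantiomer becomes a separable diastereomer after step 12.

Step 9
Reactants: 14 methyl (4S)-4-hydroxy-5-methylhex-5-enoate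
Product: 15 methyl (4S)-4-(TBSO)-5-methylhex-5-enoate
Conditions: TBSCl, imidazole, DMF, 0 °C → rt
Reagents that add atoms: tert-butyldimethylsilyl chloride, CC(C)(C)[Si](C)(C)Cl
Why: Imidazole-promoted silylation protects the alcohol before it can lactonise onto the ester.

Step 10
Reactants: 15 methyl (4S)-4-(TBSO)-5-methylhex-5-enoate
Product: 16 (4S)-4-(TBSO)-5-methylhex-5-enoic acid
Conditions: LiOH·H2O, THF/MeOH/H2O, rt; 1 M HCl to pH 4 at 0 °C
Reagents that add atoms: lithium hydroxide, [Li+].[OH-]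
Why: Saponification of the methyl ester; the secondary TBS ether is stable to hydroxide and to brief mild acidification.

Step 11
Reactants: 16 (4S)-4-(TBSO)-5-methylhex-5-enoic acid; 17 (4S)-4-benzyl-1,3-oxazolidin-2-one
Product: 19 (4S)-4-benzyl-3-[(4S)-4-(TBSO)-5-methylhex-5-enoyl]-1,3-oxazolidin-2-one, via mixed anhydride 18 (not isolated)
Conditions: pivaloyl chloride, Et3N, THF, −20 °C; then 17, LiCl, −20 °C → rt
Reagents that add atoms: none
Why: Mixed-anhydride N-acylation of the Evans auxiliary; the hindered pivaloyl carbonyl directs attack to the desired acyl group.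

**Key step and lactone**

Step 12
Reactants: 19 (4S)-4-benzyl-3-[(4S)-4-(TBSO)-5-methylhex-5-enoyl]-1,3-oxazolidin-2-one; 9 (2Z)-3-(PMBO-methyl)hepta-2,6-dienal
Product: 22 (4S)-4-benzyl-3-[(2S,3R,4Z)-3-hydroxy-5-(PMBO-methyl)-2-[(2S)-2-(TBSO)-3-methylbut-3-en-1-yl]nona-4,8-dienoyl]-1,3-oxazolidin-2-one, via boron enolate 20 (not isolated), via boron aldolate 21 (not isolated)
Conditions: Bu2BOTf (1.2 equiv), iPr2NEt (1.4 equiv), CH2Cl2, −78 → 0 °C; 9, −78 → 0 °C; pH 7 buffer, MeOH, H2O2, 0 °C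
Reagents that add atoms: none
Why: Intermolecular Evans syn-aldol: the (Z)-boron enolate reacts through a Zimmerman–Traxler chair on the face opposite the benzyl group, forming C6–C7 and setting C7 and C6 as the syn pair that becomes the cis-lactone (6R,7R in the target).

Step 13
Reactants: 22 aldol adduct (name as in step 12)
Product: 23 (2S,3R,4Z)-3-hydroxy-N-methoxy-N-methyl-5-(PMBO-methyl)-2-[(2S)-2-(TBSO)-3-methylbut-3-en-1-yl]nona-4,8-dienamide
Conditions: MeONHMe·HCl (3 equiv), AlMe3 (3 equiv), CH2Cl2, −20 → 0 °C; aq. potassium sodium tartrate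
Reagents that add atoms: N,O-dimethylhydroxylamine hydrochloride, CNOC.Cl
Why: Aluminium-amide transamidation, assisted by the free β-hydroxyl, removes the auxiliary without epimerising C7.

Step 14
Reactants: 23 β-hydroxy Weinreb amide (name as in step 13)
Product: 24 (2S,3R,4Z)-N-methoxy-N-methyl-5-(PMBO-methyl)-2-[(2S)-2-(TBSO)-3-methylbut-3-en-1-yl]-3-(TESO)nona-4,8-dienamide
Conditions: TESOTf, 2,6-lutidine, CH2Cl2, −78 → 0 °C
Reagents that add atoms: triethylsilyl trifluoromethanesulfonate, CC[Si](CC)(CC)OS(=O)(=O)C(F)(F)F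
Why: Silylation of the hindered secondary allylic alcohol with a labile TES group blocks retro-aldol and base-mediated side reactions in the next two steps.

Step 15
Reactants: 24 TES-protected Weinreb amide (name as in step 14)
Product: 25 (3S,4R,5Z)-6-(PMBO-methyl)-3-[(2S)-2-(TBSO)-3-methylbut-3-en-1-yl]-4-(TESO)deca-5,9-dien-2-one
Conditions: MeMgBr (3 equiv), THF, 0 °C; aq. NH4Cl
Reagents that add atoms: methylmagnesium bromide, C[Mg]Br
Why: Weinreb ketone synthesis installs C13 as a methyl ketone without over-addition.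

Step 16
Reactants: 25 methyl ketone (name as in step 15)
Product: 27 (3S,4R,5Z)-6-(PMBO-methyl)-3-[(2S)-2-(TBSO)-3-methylbut-3-en-1-yl]-4-(TESO)deca-1,5,9-trien-2-yl trifluoromethanesulfonate, via potassium enolate 26 (not isolated)
Conditions: KN(SiMe3)2 (1.3 equiv), THF, −78 °C; PhNTf2, −78 → −20 °C
Reagents that add atoms: N-phenylbis(trifluoromethanesulfonimide), O=S(=O)(N(c1ccccc1)S(=O)(=O)C(F)(F)F)C(F)(F)F
Why: Kinetic enolisation with a bulky amide base removes a methyl proton rather than the hindered C7 methine, and O-triflation traps the terminal enolate without touching C7.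

Step 17
Reactants: 27 vinyl triflate (name as in step 16)
Product: 28 (3S,4R,5Z)-4-hydroxy-6-(PMBO-methyl)-3-[(2S)-2-(TBSO)-3-methylbut-3-en-1-yl]deca-1,5,9-trien-2-yl trifluoromethanesulfonate
Conditions: PPTS (0.2 equiv), MeOH/CH2Cl2, 0 °C → rt
Reagents that add atoms: none
Why: Mild acid-catalysed solvolysis removes the TES ether selectively; the hindered secondary TBS ether, the PMB ether and the vinyl triflate survive.

Step 18
Reactants: 28 hydroxy vinyl triflate (name as in step 17)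
Product: 29 (4R,5R)-3-methylidene-5-[(1Z)-2-(PMBO-methyl)hexa-1,5-dien-1-yl]-4-[(2S)-2-(TBSO)-3-methylbut-3-en-1-yl]oxolan-2-one
Conditions: Pd(PPh3)4 (10 mol%), CO (1 atm), nBu3N, LiCl, MeCN, 65 °C
Reagents that add atoms: carbon monoxide, [C-]#[O+]
Why: Palladium-catalysed carbonylative lactonisation: oxidative addition of zerovalent palladium to the vinyl triflate, CO insertion and capture of the acyl–Pd by the C6 hydroxyl give the cis-fused α-methylene-γ-lactone with C6 and C7 untouched.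

**End game**

Step 19
Reactants: 29 lactone (name as in step 18)
Product: 30 (4R,5R)-5-[(1Z)-2-(hydroxymethyl)hexa-1,5-dien-1-yl]-3-methylidene-4-[(2S)-2-(TBSO)-3-methylbut-3-en-1-yl]oxolan-2-one
Conditions: DDQ (1.3 equiv), CH2Cl2/pH 7 buffer (10:1), 0 °C
Reagents that add atoms: none
Why: Oxidative PMB cleavage via the benzylic oxocarbenium ion frees only the C15 alcohol; the silyl ether and lactone are inert.

Step 20
Reactants: 30 C15 alcohol (name as in step 19)
Product: 31 (2Z)-2-(but-3-en-1-yl)-3-{(2R,3R)-4-methylidene-5-oxo-3-[(2S)-2-(TBSO)-3-methylbut-3-en-1-yl]oxolan-2-yl}prop-2-en-1-yl 3-methylbutanoate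
Conditions: 3-methylbutanoyl chloride, pyridine, DMAP (cat.), CH2Cl2, 0 °C
Reagents that add atoms: 3-methylbutanoyl chloride, CC(C)CC(=O)Cl
Why: Acylation of the only free (primary) hydroxyl installs the isovalerate.

Step 21
Reactants: 31 isovalerate (name as in step 20)
Product: 32 (2Z)-2-(but-3-en-1-yl)-3-{(2R,3R)-3-[(2S)-2-hydroxy-3-methylbut-3-en-1-yl]-4-methylidene-5-oxooxolan-2-yl}prop-2-en-1-yl 3-methylbutanoate
Conditions: HF·pyridine, pyridine, THF, 0 °C → rt
Reagents that add atoms: none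
Why: Buffered fluoride desilylation removes the TBS group without ester cleavage or conjugate addition to the α-methylene lactone.

Step 22
Reactants: 32 C9 alcohol (name as in step 21)
Product: 33 (2Z)-3-{(2R,3R)-3-[(2S)-2-acetoxy-3-methylbut-3-en-1-yl]-4-methylidene-5-oxooxolan-2-yl}-2-(but-3-en-1-yl)prop-2-en-1-yl 3-methylbutanoate
Conditions: Ac2O, pyridine, DMAP (cat.), CH2Cl2, 0 °C → rt
Reagents that add atoms: acetic anhydride, CC(=O)OC(C)=O
Why: DMAP-catalysed acetylation of the secondary allylic alcohol proceeds with retention at C9.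

Step 23
Reactants: 33 diene diester (name as in step 22)
Product: 34 [(3aR,5S,6Z,10Z,11aR)-5-acetoxy-6-methyl-3-methylidene-2-oxo-2,3,3a,4,5,8,9,11a-octahydrocyclodeca[b]furan-10-yl]methyl 3-methylbutanoate (CNP0398030.1)
Conditions: second-generation Hoveyda–Grubbs catalyst (H2IMes)Cl2Ru=CH(C6H4-2-OiPr) (15 mol%), 1,4-benzoquinone (30 mol%), toluene (1 mM), 80 °C
Reagents that add atoms: none
Why: Ring-closing metathesis between the C1 vinyl and C10 isopropenyl groups, pre-organised by the cis-lactone, closes the ten-membered ring; a ring that already holds one ring-trans trisubstituted alkene is expected to take the new one as the less strained ring-cis (Z) isomer, and no stereocentre is touched.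

**Compound list**

1 | prop-2-yn-1-ol | C#CCO | starting material
2 | 1-methoxy-4-[(prop-2-yn-1-yloxy)methyl]benzene | C#CCOCc1ccc(OC)cc1 | intermediate
3 | {3-[(4-methoxybenzyl)oxy]prop-1-yn-1-yl}lithium (not isolated) | [Li]C#CCOCc1ccc(OC)cc1 | intermediate
4 | methyl 4-[(4-methoxybenzyl)oxy]but-2-ynoate | COC(=O)C#CCOCc1ccc(OC)cc1 | intermediate
5 | but-3-en-1-ylmagnesium bromide | C=CCC[Mg]Br | starting material
6 | methyl 2-cuprio-3-(PMBO-methyl)hepta-2,6-dienoate, Cu cis to the butenyl chain (not isolated) | COC(=O)/C([Cu])=C(\COCc1ccc(OC)cc1)CCC=C | intermediate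
7 | methyl (2Z)-3-(PMBO-methyl)hepta-2,6-dienoate | COC(=O)/C=C(\COCc1ccc(OC)cc1)CCC=C | intermediate
8 | (2Z)-3-(PMBO-methyl)hepta-2,6-dien-1-ol | OC/C=C(\COCc1ccc(OC)cc1)CCC=C | intermediate
9 | (2Z)-3-(PMBO-methyl)hepta-2,6-dienal | O=C/C=C(\COCc1ccc(OC)cc1)CCC=C | intermediate
10 | methyl 4-chloro-4-oxobutanoate | COC(=O)CCC(=O)Cl | starting material
11 | methyl 4-[methoxy(methyl)amino]-4-oxobutanoate | COC(=O)CCC(=O)N(C)OC | intermediate
12 | prop-1-en-2-ylmagnesium bromide | C=C(C)[Mg]Br | starting material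
13 | methyl 5-methyl-4-oxohex-5-enoate | COC(=O)CCC(=O)C(C)=C | intermediate
14 | methyl (4S)-4-hydroxy-5-methylhex-5-enoate | COC(=O)CC[C@H](O)C(C)=C | intermediate
15 | methyl (4S)-4-(TBSO)-5-methylhex-5-enoate | COC(=O)CC[C@H](O[Si](C)(C)C(C)(C)C)C(C)=C | intermediate
16 | (4S)-4-(TBSO)-5-methylhex-5-enoic acid | OC(=O)CC[C@H](O[Si](C)(C)C(C)(C)C)C(C)=C | intermediate
17 | (4S)-4-benzyl-1,3-oxazolidin-2-one | O=C1N[C@@H](Cc2ccccc2)CO1 | starting material
18 | (4S)-4-(TBSO)-5-methylhex-5-enoic pivalic anhydride (not isolated) | CC(C)(C)C(=O)OC(=O)CC[C@H](O[Si](C)(C)C(C)(C)C)C(C)=C | intermediate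
19 | (4S)-4-benzyl-3-[(4S)-4-(TBSO)-5-methylhex-5-enoyl]-1,3-oxazolidin-2-one | O=C(CC[C@H](O[Si](C)(C)C(C)(C)C)C(C)=C)N1[C@@H](Cc2ccccc2)COC1=O | intermediate
20 | (Z)-dibutylboron enolate of 19 (not isolated) | CCCCB(CCCC)O/C(=C\C[C@H](O[Si](C)(C)C(C)(C)C)C(C)=C)N1[C@@H](Cc2ccccc2)COC1=O | intermediate
21 | O-dibutylboryl aldolate of 22 (not isolated) | O=C([C@@H](C[C@H](O[Si](C)(C)C(C)(C)C)C(C)=C)[C@H](OB(CCCC)CCCC)/C=C(\COCc1ccc(OC)cc1)CCC=C)N1[C@@H](Cc2ccccc2)COC1=O | intermediate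
22 | (4S)-4-benzyl-3-[(2S,3R,4Z)-3-hydroxy-5-(PMBO-methyl)-2-[(2S)-2-(TBSO)-3-methylbut-3-en-1-yl]nona-4,8-dienoyl]-1,3-oxazolidin-2-one | O=C([C@@H](C[C@H](O[Si](C)(C)C(C)(C)C)C(C)=C)[C@H](O)/C=C(\COCc1ccc(OC)cc1)CCC=C)N1[C@@H](Cc2ccccc2)COC1=O | intermediate
23 | (2S,3R,4Z)-3-hydroxy-N-methoxy-N-methyl-5-(PMBO-methyl)-2-[(2S)-2-(TBSO)-3-methylbut-3-en-1-yl]nona-4,8-dienamide | CON(C)C(=O)[C@@H](C[C@H](O[Si](C)(C)C(C)(C)C)C(C)=C)[C@H](O)/C=C(\COCc1ccc(OC)cc1)CCC=C | intermediate
24 | (2S,3R,4Z)-N-methoxy-N-methyl-5-(PMBO-methyl)-2-[(2S)-2-(TBSO)-3-methylbut-3-en-1-yl]-3-(TESO)nona-4,8-dienamide | CON(C)C(=O)[C@@H](C[C@H](O[Si](C)(C)C(C)(C)C)C(C)=C)[C@H](O[Si](CC)(CC)CC)/C=C(\COCc1ccc(OC)cc1)CCC=C | intermediate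
25 | (3S,4R,5Z)-6-(PMBO-methyl)-3-[(2S)-2-(TBSO)-3-methylbut-3-en-1-yl]-4-(TESO)deca-5,9-dien-2-one | CC(=O)[C@@H](C[C@H](O[Si](C)(C)C(C)(C)C)C(C)=C)[C@H](O[Si](CC)(CC)CC)/C=C(\COCc1ccc(OC)cc1)CCC=C | intermediate
26 | terminal potassium enolate of 25 (not isolated) | C=C(O[K])[C@@H](C[C@H](O[Si](C)(C)C(C)(C)C)C(C)=C)[C@H](O[Si](CC)(CC)CC)/C=C(\COCc1ccc(OC)cc1)CCC=C | intermediate
27 | (3S,4R,5Z)-6-(PMBO-methyl)-3-[(2S)-2-(TBSO)-3-methylbut-3-en-1-yl]-4-(TESO)deca-1,5,9-trien-2-yl trifluoromethanesulfonate | C=C(OS(=O)(=O)C(F)(F)F)[C@@H](C[C@H](O[Si](C)(C)C(C)(C)C)C(C)=C)[C@H](O[Si](CC)(CC)CC)/C=C(\COCc1ccc(OC)cc1)CCC=C | intermediate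
28 | (3S,4R,5Z)-4-hydroxy-6-(PMBO-methyl)-3-[(2S)-2-(TBSO)-3-methylbut-3-en-1-yl]deca-1,5,9-trien-2-yl trifluoromethanesulfonate | C=C(OS(=O)(=O)C(F)(F)F)[C@@H](C[C@H](O[Si](C)(C)C(C)(C)C)C(C)=C)[C@H](O)/C=C(\COCc1ccc(OC)cc1)CCC=C | intermediate
29 | (4R,5R)-3-methylidene-5-[(1Z)-2-(PMBO-methyl)hexa-1,5-dien-1-yl]-4-[(2S)-2-(TBSO)-3-methylbut-3-en-1-yl]oxolan-2-one | C=C1C(=O)O[C@H](/C=C(\COCc2ccc(OC)cc2)CCC=C)[C@@H]1C[C@H](O[Si](C)(C)C(C)(C)C)C(C)=C | intermediate
30 | (4R,5R)-5-[(1Z)-2-(hydroxymethyl)hexa-1,5-dien-1-yl]-3-methylidene-4-[(2S)-2-(TBSO)-3-methylbut-3-en-1-yl]oxolan-2-one | C=C1C(=O)O[C@H](/C=C(\CO)CCC=C)[C@@H]1C[C@H](O[Si](C)(C)C(C)(C)C)C(C)=C | intermediate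
31 | (2Z)-2-(but-3-en-1-yl)-3-{(2R,3R)-4-methylidene-5-oxo-3-[(2S)-2-(TBSO)-3-methylbut-3-en-1-yl]oxolan-2-yl}prop-2-en-1-yl 3-methylbutanoate | C=C1C(=O)O[C@H](/C=C(\COC(=O)CC(C)C)CCC=C)[C@@H]1C[C@H](O[Si](C)(C)C(C)(C)C)C(C)=C | intermediate
32 | (2Z)-2-(but-3-en-1-yl)-3-{(2R,3R)-3-[(2S)-2-hydroxy-3-methylbut-3-en-1-yl]-4-methylidene-5-oxooxolan-2-yl}prop-2-en-1-yl 3-methylbutanoate | C=C1C(=O)O[C@H](/C=C(\COC(=O)CC(C)C)CCC=C)[C@@H]1C[C@H](O)C(C)=C | intermediate
33 | (2Z)-3-{(2R,3R)-3-[(2S)-2-acetoxy-3-methylbut-3-en-1-yl]-4-methylidene-5-oxooxolan-2-yl}-2-(but-3-en-1-yl)prop-2-en-1-yl 3-methylbutanoate | C=C1C(=O)O[C@H](/C=C(\COC(=O)CC(C)C)CCC=C)[C@@H]1C[C@H](OC(C)=O)C(C)=C | intermediate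
34 | [(3aR,5S,6Z,10Z,11aR)-5-acetoxy-6-methyl-3-methylidene-2-oxo-2,3,3a,4,5,8,9,11a-octahydrocyclodeca[b]furan-10-yl]methyl 3-methylbutanoate (CNP0398030.1) | C=C1C(=O)O[C@@H]2/C=C(\COC(=O)CC(C)C)CC/C=C(/C)[C@@H](OC(C)=O)C[C@H]12 | target

**Totals**

Total step count: 23. Longest linear sequence: 18 steps (steps 6–11, then 12–23, from methyl 4-chloro-4-oxobutanoate). Fragment A adds 5 steps (1–5) off that line.

**Steps most likely to fail, with fallbacks**

Step 23 (ring-closing metathesis). Closing a ten-membered carbocycle onto a 1,1-disubstituted alkene that carries an allylic acetate may be slow, give oligomers, or give some of the ring-trans isomer. The fallback sets out from 32 and comes back at 34. The ring is closed one step earlier on the free allylic alcohol 32 with second-generation Grubbs catalyst (H2IMes)(PCy3)Cl2Ru=CHPh in CH2Cl2 at 40 °C and 0.5 mM. The small hydroxyl next to the isopropenyl group lowers the steric demand at the reacting alkene and can assist the catalyst. This gives the ring-closed C9 alcohol F1, which is acetylated with Ac2O, pyridine and DMAP to 34.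

Step 16 (regioselective enol triflate). Competing deprotonation at C7 would epimerise it or eliminate the C6 silyloxy group. The fallback sets out from 24 and comes back at 29, so it also bypasses steps 17 and 18. Weinreb amide 24 is reduced with iBu2AlH in THF at −78 °C to the TES-protected aldehyde F2. Homologation with lithiated trimethylsilyldiazomethane (Me3SiCHN2, nBuLi, THF, −78 °C → rt; Colvin rearrangement) gives the TES-protected terminal alkyne F3. PPTS in MeOH removes the TES group to give the homopropargylic alcohol F4. Cyclocarbonylation of this alkynol (PdCl2, PPh3, SnCl2, CO 7 atm, MeCN, 75 °C) builds the α-methylene lactone 29 directly.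

Step 8 (CBS reduction). An isopropenyl ketone with a primary alkyl chain on the other side may give only moderate enantioselectivity. The fallback sets out from 13 and comes back at 14. Luche reduction (NaBH4, CeCl3·7H2O, MeOH, −40 °C) gives the racemic hydroxy ester F5. Sharpless kinetic resolution (Ti(OiPr)4, D-(−)-diisopropyl tartrate, tBuOOH 0.6 equiv, 4 Å sieves, CH2Cl2, −20 °C) epoxidises the (R)-enantiomer to the epoxy alcohol F6, which is removed by chromatography. The unreacted (S)-alcohol 14 is recovered in high enantiomeric purity.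

**Further compounds**

F1 | step 23 | [(3aR,5S,6Z,10Z,11aR)-5-hydroxy-6-methyl-3-methylidene-2-oxo-2,3,3a,4,5,8,9,11a-octahydrocyclodeca[b]furan-10-yl]methyl 3-methylbutanoate | C=C1C(=O)O[C@@H]2/C=C(\COC(=O)CC(C)C)CC/C=C(/C)[C@@H](O)C[C@H]12
F2 | step 16 | (2S,3R,4Z)-5-(PMBO-methyl)-2-[(2S)-2-(TBSO)-3-methylbut-3-en-1-yl]-3-(TESO)nona-4,8-dienal | O=C[C@@H](C[C@H](O[Si](C)(C)C(C)(C)C)C(C)=C)[C@H](O[Si](CC)(CC)CC)/C=C(\COCc1ccc(OC)cc1)CCC=C
F3 | step 16 | (3R,4R,5Z)-6-(PMBO-methyl)-3-[(2S)-2-(TBSO)-3-methylbut-3-en-1-yl]-4-(TESO)deca-5,9-dien-1-yne | C#C[C@@H](C[C@H](O[Si](C)(C)C(C)(C)C)C(C)=C)[C@H](O[Si](CC)(CC)CC)/C=C(\COCc1ccc(OC)cc1)CCC=C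
F4 | step 16 | (3R,4R,5Z)-6-(PMBO-methyl)-3-[(2S)-2-(TBSO)-3-methylbut-3-en-1-yl]deca-5,9-dien-1-yn-4-ol | C#C[C@@H](C[C@H](O[Si](C)(C)C(C)(C)C)C(C)=C)[C@H](O)/C=C(\COCc1ccc(OC)cc1)CCC=C
F5 | step 8 | methyl (4RS)-4-hydroxy-5-methylhex-5-enoate (racemate) | COC(=O)CCC(O)C(C)=C
F6 | step 8 | methyl (4R)-4-hydroxy-4-[(2S)-2-methyloxiran-2-yl]butanoate | COC(=O)CC[C@@H](O)[C@]1(C)CO1
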